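**Retrosynthetic overview**
1. Last ring (dihydropyran acetal): cutting the enol-O–acetal-C bond and both acetates gives a 1,5-dialdehyde; in the same operation the oxepane O–CH2 bond is cut by retro-oxa-Michael, leading to the 2-methylene-1,5-dialdehyde 24 with a masked cyclopropane-1,1-dimethanol.
2. Enabling feature: the sp2 ring carbon of the dihydropyran next to O–CH= is the same carbon that carries the oxepane CH2–O, so this CH2 is β to the latent aldehyde (O–CH=) and the acetal carbon is its 1,5-partner; of the two CH2O arms on the quaternary cyclopropane carbon only the one cis to the side chain can reach.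
3. Cycloheptane: tertiary carbinol from ketone + MeMgBr; ketone from a spiro-dithiane closed by intramolecular alkylation of a 2-lithio-1,3-dithiane with a chloroethyl arm held trans on the cyclopropane.
4. Open chain: the two contiguous CH centres from an amine-catalysed syn-Michael addition of 3-(PMB-oxy)propanal to a cyclopropyl alkylidene malonate (malonate later becomes the 2-substituted allyl alcohol); cyclopropane from an amine-catalysed Michael-initiated ring closure of an E-enal with bromomalonate.
5. Order of ring formation: cyclopropane (step 3), cycloheptane (step 13), oxepane and then dihydropyran (both in step 18).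

Key step: step 18

Assumption: the stereodescriptors of the given SMILES are taken literally, which puts the two carbocycle bonds trans on the cyclopropane (a trans-bicyclo[5.1.0]octane) and the oxepane cis on it; the route is built for exactly this isomer.

**Route**

Step 1
Reactants: 1 but-3-en-1-ol
Product: 2 tert-butyl(but-3-en-1-yloxy)diphenylsilane
Conditions: t-BuPh2SiCl, imidazole, DMF, 0 °C → rt
Reagents that add atoms: tert-butyl(chloro)diphenylsilane, CC(C)(C)[Si](Cl)(c1ccccc1)c1ccccc1
Why: Standard silyl ether protection of a primary alcohol, chosen because the group must survive LiAlH4 at reflux in step 8; no stereocentre is involved.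

Step 2
Reactants: 2 tert-butyl(but-3-en-1-yloxy)diphenylsilane; 3 (E)-but-2-enal
Product: 4 (E)-5-[(tert-butyldiphenylsilyl)oxy]pent-2-enal
Conditions: second-generation Hoveyda–Grubbs catalyst RuCl2(H2IMes)(=CH-C6H4-2-OiPr) (3 mol%), excess 3, CH2Cl2, 40 °C
Reagents that add atoms: none
Why: Olefin cross-metathesis of a terminal alkene with crotonaldehyde should give the conjugated E-enal under thermodynamic control with loss of propene.

Step 3
Reactants: 4 (E)-5-[(tert-butyldiphenylsilyl)oxy]pent-2-enal; 5 diethyl bromomalonate
Product: 6 diethyl (2R,3R)-2-{2-[(tert-butyldiphenylsilyl)oxy]ethyl}-3-formylcyclopropane-1,1-dicarboxylate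
Conditions: (S)-2-[diphenyl(trimethylsilyloxy)methyl]pyrrolidine (20 mol%), 2,6-lutidine, CH2Cl2, 0 °C → rt
Reagents that add atoms: none
Why: Iminium-catalysed Michael-initiated ring closure, in which bromomalonate adds to the β-carbon on the face left open by the diphenyl(silyloxy)methyl group of the (S)-catalyst and the resulting enamine displaces bromide (3-exo-tet), so the E-alkene geometry becomes the trans-cyclopropane and the catalyst sets the absolute configuration.

Step 4
Reactants: 6 formylcyclopropane diester; 7 dimethyl malonate
Product: 8 diethyl (2R,3R)-2-{2-[(tert-butyldiphenylsilyl)oxy]ethyl}-3-[2,2-bis(methoxycarbonyl)ethenyl]cyclopropane-1,1-dicarboxylate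
Conditions: TiCl4, pyridine, THF, 0 °C → rt
Reagents that add atoms: none
Why: TiCl4/pyridine-mediated Knoevenagel condensation, used instead of a secondary-amine protocol so that the formylcyclopropane diester is not opened through an enamine; no new stereocentre is formed.

Step 5
Reactants: 9 3-[(4-methoxybenzyl)oxy]propan-1-ol
Product: 10 3-[(4-methoxybenzyl)oxy]propanal
Conditions: Dess–Martin periodinane, CH2Cl2, rt
Reagents that add atoms: none
Why: Dess–Martin oxidation of a primary alcohol to the aldehyde leaves the PMB ether untouched.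

Step 6
Reactants: 8 cyclopropyl alkylidene malonate; 10 3-[(4-methoxybenzyl)oxy]propanal
Product: 11 diethyl (2R,3R)-2-{2-[(tert-butyldiphenylsilyl)oxy]ethyl}-3-{(2R,3S)-3-formyl-1,1-bis(methoxycarbonyl)-4-[(4-methoxybenzyl)oxy]butan-2-yl}cyclopropane-1,1-dicarboxylate
Conditions: (S)-2-[diphenyl(trimethylsilyloxy)methyl]pyrrolidine (20 mol%), PhCO2H (20 mol%), excess 10, toluene, 4 °C
Reagents that add atoms: none
Why: Enamine-catalysed Michael addition of an aldehyde to an alkylidene malonate, in which the E-enamine of 10 reacts on the face not shielded by the catalyst through the acyclic synclinal transition state, so the α-centre is set by catalyst control and the β-centre follows as the syn diastereomer.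

Step 7
Reactants: 11 Michael adduct aldehyde
Product: 12 1,3-dithiane of 11 (formyl group converted into 1,3-dithian-2-yl; all stereocentres as in 11)
Conditions: propane-1,3-dithiol, BF3·OEt2 (cat.), CH2Cl2, −20 °C
Reagents that add atoms: propane-1,3-dithiol, SCCCS
Why: Lewis-acid-catalysed dithioacetalisation, run directly on crude 11 to avoid epimerisation next to the aldehyde, gives a group that resists hydride in step 8 and serves as the acyl-anion equivalent in step 13.

Step 8
Reactants: 12 dithiane tetraester
Product: 14 triol with cyclopropane-1,1-dimethanol and 2-substituted allyl alcohol units, via sodium malonate enolate 13 (not isolated)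
Conditions: NaH, DME, 0 °C → rt; then LiAlH4, reflux
Reagents that add atoms: none
Why: Hydride reduction of a malonate enolate should proceed by reduction of one ester, β-elimination to the 2-substituted acrylate and 1,2-reduction to the 2-substituted allylic alcohol, while the non-enolisable cyclopropane gem-diester is reduced normally to the 1,3-diol and no stereocentre is touched.

Step 9
Reactants: 14 triol
Product: 15 spiro-acetonide (5,7-dioxaspiro[2.5]octane) with free allylic alcohol
Conditions: Me2C(OMe)2, PPTS (cat.), acetone, rt
Reagents that add atoms: 2,2-dimethoxypropane, COC(C)(C)OC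
Why: Acetonide formation under thermodynamic control selects the 1,3-diol (six-membered 1,3-dioxane) and leaves the isolated allylic alcohol free.

Step 10
Reactants: 15 acetonide allylic alcohol
Product: 16 bis-PMB ether
Conditions: NaH, 4-MeOC6H4CH2Cl, Bu4NI (cat.), THF/DMF, 0 °C → rt
Reagents that add atoms: 4-methoxybenzyl chloride, COc1ccc(CCl)cc1
Why: Williamson etherification masks the allylic alcohol with the same group as the other primary oxygen, so that both are released together in step 16.

Step 11
Reactants: 16 bis-PMB ether
Product: 17 primary alcohol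
Conditions: Bu4NF, THF, rt
Reagents that add atoms: none
Why: Fluoride-induced desilylation frees only the silyl-protected primary alcohol; acetonide, PMB ethers and dithiane are stable.

Step 12
Reactants: 17 primary alcohol
Product: 18 primary chloride
Conditions: PPh3, CCl4, CH2Cl2, 40 °C
Reagents that add atoms: tetrachloromethane, ClC(Cl)(Cl)Cl
Why: The Appel reaction converts the primary alcohol into the chloride under neutral conditions, and a chloride is chosen because it does not undergo halogen–lithium exchange in step 13.

Step 13
Reactants: 18 chloro dithiane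
Product: 20 spiro-dithiane of the trans-fused bicyclo[5.1.0]octanone, via 2-lithio-1,3-dithiane 19 (not isolated)
Conditions: n-BuLi, THF/HMPA, −78 → 0 °C, 0.005 M
Reagents that add atoms: none
Why: Corey–Seebach-type intramolecular alkylation, in which the lithiated dithiane displaces the primary chloride in an irreversible 7-exo-tet closure that is the only ring size the tether allows (the five-membered alternatives would be trans-fused to the cyclopropane), so C–C bond and LiCl formation should pay for the strain of the trans-fused ring while the existing stereocentres are not epimerisable.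

Step 14
Reactants: 20 spiro-dithiane
Product: 21 cycloheptanone
Conditions: MeI, CaCO3, MeCN/H2O (9:1), 45 °C
Reagents that add atoms: water, O
Why: S-Alkylative hydrolysis of the dithiane under buffered, near-neutral conditions should unmask the ketone without epimerising the adjacent CH(CH2OPMB) centre.

Step 15
Reactants: 21 cycloheptanone
Product: 22 tertiary alcohol
Conditions: MeMgBr, CH2Cl2/Et2O, −78 °C
Reagents that add atoms: methylmagnesium bromide, C[Mg]Br
Why: Chelation-controlled Grignard addition (magnesium bridging the ketone and the β-PMB-oxy oxygen) delivers methyl from the face of the neighbouring C–H, which is also the face away from the side chain on the next ring carbon, giving the tertiary hydroxyl cis to the CH2OPMB group.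

Step 16
Reactants: 22 tertiary alcohol
Product: 23 triol (allylic primary, saturated primary and tertiary hydroxyl)
Conditions: DDQ, CH2Cl2/pH 7 buffer (10:1), 0 °C
Reagents that add atoms: none
Why: Oxidative cleavage of both PMB ethers by DDQ in wet solvent, which hydrolyses any benzylidene acetal formed with the tertiary hydroxyl.

Step 17
Reactants: 23 triol
Product: 24 2-methylene-1,5-dialdehyde (acetonide and tertiary hydroxyl retained)
Conditions: (COCl)2, DMSO, CH2Cl2, −78 °C; then Et3N, −78 → −30 °C
Reagents that add atoms: none
Why: Swern oxidation activates both primary alcohols before any aldehyde exists, so the 1,5-diol should give the dialdehyde and not a lactone via a lactol, and the tertiary alcohol is not oxidised.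

Step 18
Reactants: 24 2-methylene-1,5-dialdehyde
Product: 28 CNP0250836.2 (target), via diol dialdehyde 25 (not isolated), via oxepane enol 26 (not isolated), via lactol 27 (not isolated)
Conditions: AcOH/THF/H2O (3:1:1), 35 °C; evaporate; Et3N (0.2 equiv), CH2Cl2, rt; then Ac2O, pyridine, 0 °C → rt
Reagents that add atoms: acetic anhydride, CC(=O)OC(C)=O
Why: Aqueous acetic acid hydrolyses the spiro-acetonide to the cyclopropane-1,1-dimethanol 25, whose arm cis to the side chain adds to the terminal carbon of the 2-substituted acrolein (7-endo-trig oxa-Michael addition, closing the oxepane); the enol 26 created by that addition then adds through oxygen to the neighbouring aldehyde (6-exo-trig hemiacetalisation) to give the enol-lactol 27, which acetic anhydride traps together with the remaining primary alcohol. The closest known reaction types are domino oxa-Michael/hemiacetalisation sequences of enals and the cyclisation of iridodial-type 1,5-dialdehydes to enol-lactols followed by acetylation. The quaternary cyclopropane carbon becomes a stereocentre by geometry alone, because only the cis arm can span a cis-fused 3-oxabicyclo[5.1.0]octane, and the acetal carbon is set under thermodynamic (anomeric) control with the acetoxy group axial and trans to the ring bond on the neighbouring carbon, while the two ring-fusion centres come unchanged from 24. The step needs the cis primary hydroxyl to win over the trans arm and the tertiary hydroxyl: the conjugate additions are reversible, the trans arm would give a trans-fused oxepane, and the ether from the tertiary hydroxyl could reach an enol-lactol only as a bridgehead enol ether of a bicyclo[3.3.1]nonene, so only the desired adduct should drain into the stable acetal. The dihydropyran cannot close before the oxepane, and closes in the right sense, because the enol oxygen it needs is generated at the correct carbon only by the conjugate addition.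

**Compound list**
1 | but-3-en-1-ol | C=CCCO | starting material
2 | tert-butyl(but-3-en-1-yloxy)diphenylsilane | C=CCCO[Si](c1ccccc1)(c1ccccc1)C(C)(C)C | intermediate
3 | (E)-but-2-enal (crotonaldehyde) | C/C=C/C=O | starting material
4 | (E)-5-[(tert-butyldiphenylsilyl)oxy]pent-2-enal | O=C/C=C/CCO[Si](c1ccccc1)(c1ccccc1)C(C)(C)C | intermediate
5 | diethyl bromomalonate | CCOC(=O)C(Br)C(=O)OCC | starting material
6 | diethyl (2R,3R)-2-{2-[(tert-butyldiphenylsilyl)oxy]ethyl}-3-formylcyclopropane-1,1-dicarboxylate (formyl and side chain trans) | CCOC(=O)C1(C(=O)OCC)[C@H](C=O)[C@H]1CCO[Si](c1ccccc1)(c1ccccc1)C(C)(C)C | intermediate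
7 | dimethyl malonate | COC(=O)CC(=O)OC | starting material
8 | diethyl (2R,3R)-2-{2-[(tert-butyldiphenylsilyl)oxy]ethyl}-3-[2,2-bis(methoxycarbonyl)ethenyl]cyclopropane-1,1-dicarboxylate | CCOC(=O)C1(C(=O)OCC)[C@H](C=C(C(=O)OC)C(=O)OC)[C@H]1CCO[Si](c1ccccc1)(c1ccccc1)C(C)(C)C | intermediate
9 | 3-[(4-methoxybenzyl)oxy]propan-1-ol | COc1ccc(COCCCO)cc1 | starting material
10 | 3-[(4-methoxybenzyl)oxy]propanal | COc1ccc(COCCC=O)cc1 | intermediate
11 | syn-Michael adduct: diethyl (2R,3R)-2-{2-[(tert-butyldiphenylsilyl)oxy]ethyl}-3-{(2R,3S)-3-formyl-1,1-bis(methoxycarbonyl)-4-[(4-methoxybenzyl)oxy]butan-2-yl}cyclopropane-1,1-dicarboxylate | CCOC(=O)C1(C(=O)OCC)[C@H]([C@@H](C(C(=O)OC)C(=O)OC)[C@H](C=O)COCc2ccc(OC)cc2)[C@H]1CCO[Si](c1ccccc1)(c1ccccc1)C(C)(C)C | intermediate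
12 | 1,3-dithiane of 11 (formyl replaced by 1,3-dithian-2-yl; stereocentres as in 11) | CCOC(=O)C1(C(=O)OCC)[C@H]([C@@H](C(C(=O)OC)C(=O)OC)[C@H](C3SCCCS3)COCc2ccc(OC)cc2)[C@H]1CCO[Si](c1ccccc1)(c1ccccc1)C(C)(C)C | intermediate
13 | sodium enolate of the dimethyl malonate unit of 12 | CCOC(=O)C1(C(=O)OCC)[C@H]([C@@H]([C-](C(=O)OC)C(=O)OC)[C@H](C3SCCCS3)COCc2ccc(OC)cc2)[C@H]1CCO[Si](c1ccccc1)(c1ccccc1)C(C)(C)C.[Na+] | intermediate
14 | triol: trans-cyclopropane-1,1-dimethanol with the 2-(silyloxy)ethyl arm and the side chain CH[C(=CH2)CH2OH]-CH(1,3-dithian-2-yl)-CH2OPMB (stereocentres as in 11) | OCC1(CO)[C@H]([C@@H](C(=C)CO)[C@H](C3SCCCS3)COCc2ccc(OC)cc2)[C@H]1CCO[Si](c1ccccc1)(c1ccccc1)C(C)(C)C | intermediate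
15 | spiro-acetonide of 14 (6,6-dimethyl-5,7-dioxaspiro[2.5]octane; allylic alcohol free) | CC1(C)OCC2(CO1)[C@H]([C@@H](C(=C)CO)[C@H](C3SCCCS3)COCc3ccc(OC)cc3)[C@H]2CCO[Si](c1ccccc1)(c1ccccc1)C(C)(C)C | intermediate
16 | bis-PMB ether of 15 | CC1(C)OCC2(CO1)[C@H]([C@@H](C(=C)COCc3ccc(OC)cc3)[C@H](C4SCCCS4)COCc3ccc(OC)cc3)[C@H]2CCO[Si](c1ccccc1)(c1ccccc1)C(C)(C)C | intermediate
17 | primary alcohol (desilylated 16) | CC1(C)OCC2(CO1)[C@H]([C@@H](C(=C)COCc3ccc(OC)cc3)[C@H](C4SCCCS4)COCc3ccc(OC)cc3)[C@H]2CCO | intermediate
18 | primary chloride from 17 | CC1(C)OCC2(CO1)[C@H]([C@@H](C(=C)COCc3ccc(OC)cc3)[C@H](C4SCCCS4)COCc3ccc(OC)cc3)[C@H]2CCCl | intermediate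
19 | 2-lithio-1,3-dithiane derived from 18 | CC1(C)OCC2(CO1)[C@H]([C@@H](C(=C)COCc3ccc(OC)cc3)[C@H](C4([Li])SCCCS4)COCc3ccc(OC)cc3)[C@H]2CCCl | intermediate
20 | spiro-dithiane of the trans-fused bicyclo[5.1.0]octane (cycloheptane closed; the two side-chain CH centres cis on the new ring) | CC1(C)OCC2(CO1)[C@H]3[C@H]2CCC4(SCCCS4)[C@H](COCc5ccc(OC)cc5)[C@@H]3C(=C)COCc5ccc(OC)cc5 | intermediate
21 | trans-fused bicyclo[5.1.0]octanone (ketone from 20) | CC1(C)OCC2(CO1)[C@H]3[C@H]2CCC(=O)[C@H](COCc4ccc(OC)cc4)[C@@H]3C(=C)COCc4ccc(OC)cc4 | intermediate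
22 | tertiary methyl carbinol (hydroxyl cis to the CH2OPMB group) | CC1(C)OCC2(CO1)[C@H]3[C@H]2CC[C@](C)(O)[C@H](COCc4ccc(OC)cc4)[C@@H]3C(=C)COCc4ccc(OC)cc4 | intermediate
23 | triol (both PMB groups removed) | CC1(C)OCC2(CO1)[C@H]3[C@H]2CC[C@](C)(O)[C@H](CO)[C@@H]3C(=C)CO | intermediate
24 | 2-methylene-1,5-dialdehyde with spiro-acetonide and free tertiary hydroxyl | CC1(C)OCC2(CO1)[C@H]3[C@H]2CC[C@](C)(O)[C@H](C=O)[C@@H]3C(=C)C=O | intermediate
25 | diol dialdehyde (acetonide of 24 hydrolysed) | OCC1(CO)[C@H]2[C@H]1CC[C@](C)(O)[C@H](C=O)[C@@H]2C(=C)C=O | intermediate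
26 | oxepane enol (oxa-Michael adduct, cis-fused 3-oxabicyclo[5.1.0]octane, hydroxymethylene enol next to the remaining aldehyde) | OC[C@@]12COCC(=CO)[C@H]3[C@@H](C=O)[C@@](C)(O)CC[C@@H]2[C@H]13 | intermediate
27 | tetracyclic enol-lactol (target with OH in place of both acetoxy groups) | OC[C@@]12COCC3=CO[C@H](O)[C@@H]4[C@H]3[C@@H]1[C@H]2CC[C@]4(C)O | intermediate
28 | CNP0250836.2, tetracyclic acetal diacetate | CC(=O)OC[C@@]12COCC3=CO[C@H](OC(C)=O)[C@@H]4[C@H]3[C@@H]1[C@H]2CC[C@]4(C)O | target

**Step count and risks**

Total step count: 18. Longest linear sequence: 17 (steps 1–4 and 6–18; step 5 is the side branch).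

Steps most likely to fail:

Step 18. What may go wrong: conjugate addition of the tertiary hydroxyl or of water instead of the cis primary hydroxyl, acid-promoted dehydration or retro-aldol cleavage of the β-hydroxy aldehyde, epimerisation next to that aldehyde, or polymerisation of the 2-substituted acrolein. The fallback sets out from 22 and returns at 28; it replaces the acid-driven one-pot on the free tertiary alcohol by a protected, base-driven stepwise endgame. The tertiary alcohol of 22 is silylated (Et3SiOTf, 2,6-lutidine, CH2Cl2, −78 °C) to the triethylsilyl ether F1. DDQ as in step 16 should give the diol F2, and Swern oxidation the silylated dialdehyde F3. The acetonide is then hydrolysed under buffered conditions that spare the tertiary silyl ether (PPTS, wet MeCN), the conjugate addition and lactol closure are completed with a catalytic amine base, and acetylation (Ac2O, pyridine) should give the silylated diacetate F4. HF·pyridine (THF/pyridine, 0 °C) then releases 28.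

Step 13. What may go wrong: the 7-exo-tet closure onto the trans-cyclopropane is slow, so that proton transfer, intermolecular alkylation or attack of the carbanion on the allylic ether competes, or the hindered dithiane is not fully lithiated. The fallback sets out from 18 and returns at 21; it replaces carbanion substitution by carbonyl addition. Hydrolysis of the dithiane (MeI, CaCO3, aqueous MeCN) gives the chloro aldehyde F5, a Finkelstein exchange (NaI, acetone) the iodo aldehyde F6, and SmI2 (THF/HMPA, −78 °C, high dilution) should close the ring by intramolecular Barbier addition to the cycloheptanol F7 (mixture of carbinol epimers). Dess–Martin periodinane oxidises F7 to ketone 21.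

Step 8. What may go wrong: conjugate over-reduction of the intermediate acrylate to the saturated alcohol, complete reduction to the 1,3-diol, or sluggish reduction of the hindered enolate. The fallback sets out from 12 and returns at 14; it builds the methylene group by a Mannich route instead of hydride elimination. One methyl ester of the malonate is saponified (LiOH, THF/H2O, 0 °C; the neopentyl-type cyclopropane ethyl esters react more slowly) to the malonic half-acid F8. Decarboxylative Mannich methylenation (Et2NH, paraformaldehyde, EtOAc, reflux) gives the 2-substituted acrylate F9. i-Bu2AlH (CH2Cl2, −78 → 0 °C) then reduces the acrylate 1,2 and the two ethyl esters to give triol 14.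

**Further compounds**
F1 | step 18 | triethylsilyl ether of tertiary alcohol 22 | CC1(C)OCC2(CO1)[C@H]3[C@H]2CC[C@](C)(O[Si](CC)(CC)CC)[C@H](COCc4ccc(OC)cc4)[C@@H]3C(=C)COCc4ccc(OC)cc4
F2 | step 18 | silylated diol (both PMB groups removed) | CC1(C)OCC2(CO1)[C@H]3[C@H]2CC[C@](C)(O[Si](CC)(CC)CC)[C@H](CO)[C@@H]3C(=C)CO
F3 | step 18 | silylated 2-methylene-1,5-dialdehyde | CC1(C)OCC2(CO1)[C@H]3[C@H]2CC[C@](C)(O[Si](CC)(CC)CC)[C@H](C=O)[C@@H]3C(=C)C=O
F4 | step 18 | triethylsilyl ether of the target diacetate | CC(=O)OC[C@@]12COCC3=CO[C@H](OC(C)=O)[C@@H]4[C@H]3[C@@H]1[C@H]2CC[C@]4(C)O[Si](CC)(CC)CC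
F5 | step 13 | chloro aldehyde (dithiane of 18 hydrolysed) | CC1(C)OCC2(CO1)[C@H]([C@@H](C(=C)COCc3ccc(OC)cc3)[C@H](C=O)COCc3ccc(OC)cc3)[C@H]2CCCl
F6 | step 13 | iodo aldehyde | CC1(C)OCC2(CO1)[C@H]([C@@H](C(=C)COCc3ccc(OC)cc3)[C@H](C=O)COCc3ccc(OC)cc3)[C@H]2CCI
F7 | step 13 | trans-fused bicyclo[5.1.0]octanol (carbinol epimers) | CC1(C)OCC2(CO1)[C@H]3[C@H]2CCC(O)[C@H](COCc4ccc(OC)cc4)[C@@H]3C(=C)COCc4ccc(OC)cc4
F8 | step 8 | malonic half-acid of 12 | CCOC(=O)C1(C(=O)OCC)[C@H]([C@@H](C(C(=O)O)C(=O)OC)[C@H](C3SCCCS3)COCc2ccc(OC)cc2)[C@H]1CCO[Si](c1ccccc1)(c1ccccc1)C(C)(C)C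
F9 | step 8 | methyl 2-substituted acrylate | CCOC(=O)C1(C(=O)OCC)[C@H]([C@@H](C(=C)C(=O)OC)[C@H](C3SCCCS3)COCc2ccc(OC)cc2)[C@H]1CCO[Si](c1ccccc1)(c1ccccc1)C(C)(C)C
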